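**Retrosynthetic overview**
1. Triphlorethol A ⇒ (global hydrogenolysis, double decarboxylation) a dibenzyl 5-aryloxy-2,4,6-trihydroxyisophthalate. Its aryl group is the benzyl-protected ring A–O–ring B unit.
2. Ring C ⇒ Dieckmann closure of an open tricarbonyl triester. That triester comes from an intermolecular crossed Claisen C-acylation joining an aryloxymalonyl C3 fragment (carrying rings A and B) to dibenzyl acetonedicarboxylate (second C3 fragment).
3. Aryloxymalonyl fragment ⇒ SN2 O-alkylation of the ring A–B phenol with dibenzyl chloromalonate, so the crowded C–O bond of ring C is made at an sp3 carbon.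
4. Ring A–B phenol ⇒ Baeyer–Villiger of a benzaldehyde ⇐ benzoate ⇐ Ullmann coupling of 3,5-bis(benzyloxy)phenol (ring A) with benzyl 3,5-bis(benzyloxy)-4-bromobenzoate (ring B).
5. Ring order: rings A and B are bought as arenes and joined first. Ring C is the only ring built, and it is built last.

Assumption: the target SMILES holds no stereocentre, so triphlorethol A is achiral and needs no enantiocontrol. The stereocentres of 14, 15 and 18 are racemic, enolisable and erased when ring C aromatises.

**Step 1**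
Reactants: 1 5-bromobenzene-1,3-diol
Product: 2 1,3-bis(benzyloxy)-5-bromobenzene
Conditions: BnBr (2.3 equiv), K2CO3 (3 equiv), DMF, 50 °C
Reagents that add atoms: benzyl bromide, BrCc1ccccc1
Why: Williamson etherification of both phenols with an SN2-reactive halide, the bromine substituent keeping the ring too electron-poor for the C-benzylation that plagues phloroglucinol itself.

**Step 2**
Reactants: 2 1,3-bis(benzyloxy)-5-bromobenzene
Product: 3 3,5-bis(benzyloxy)phenol
Conditions: Pd2(dba)3 (2 mol %), t-BuXPhos (8 mol %), KOH (3 equiv), 1,4-dioxane–H2O 1:1, 100 °C; then 1 M HCl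
Reagents that add atoms: potassium hydroxide, [K+].[OH-]
Why: Palladium-catalysed hydroxylation of an unhindered aryl bromide (Buchwald-type C–O coupling), in which the bulky biaryl phosphine favours C–O reductive elimination and the benzyl ethers are inert to hot hydroxide.

**Step 3**
Reactants: 4 4-bromo-3,5-dihydroxybenzoic acid
Product: 5 benzyl 3,5-bis(benzyloxy)-4-bromobenzoate
Conditions: BnBr (3.5 equiv), K2CO3 (4.5 equiv), DMF, 60 °C
Reagents that add atoms: benzyl bromide, BrCc1ccccc1
Why: Exhaustive Williamson-type O-alkylation of the two phenols and the carboxylate in one operation, which gives ring B its two flanking protected oxygens, a para ester and the bromide at the future ether carbon.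

**Step 4**
Reactants: 5 benzyl 3,5-bis(benzyloxy)-4-bromobenzoate; 3 3,5-bis(benzyloxy)phenol
Product: 6 benzyl 3,5-bis(benzyloxy)-4-[3,5-bis(benzyloxy)phenoxy]benzoate
Conditions: CuI (20 mol %), N,N-dimethylglycine (40 mol %), Cs2CO3 (2 equiv), 1,4-dioxane, 105 °C, Ar
Reagents that add atoms: none
Why: Ligand-accelerated Ullmann diaryl ether coupling, in which the para ester activates the C–Br bond, the ortho alkoxy oxygens can pre-coordinate monovalent copper, and the electron-rich unhindered phenol 3 is a good nucleophile.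

**Step 5**
Reactants: 6 benzyl 3,5-bis(benzyloxy)-4-[3,5-bis(benzyloxy)phenoxy]benzoate
Product: 7 {3,5-bis(benzyloxy)-4-[3,5-bis(benzyloxy)phenoxy]phenyl}methanol
Conditions: LiAlH4 (1.2 equiv), THF, 0 °C to rt; aqueous work-up
Reagents that add atoms: none
Why: Hydride reduction of the only reducible group, the ester, to the primary benzylic alcohol, with aryl, diaryl and benzyl ethers untouched.

**Step 6**
Reactants: 7 {3,5-bis(benzyloxy)-4-[3,5-bis(benzyloxy)phenoxy]phenyl}methanol
Product: 8 3,5-bis(benzyloxy)-4-[3,5-bis(benzyloxy)phenoxy]benzaldehyde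
Conditions: activated MnO2 (15 equiv), CH2Cl2, rt
Reagents that add atoms: none
Why: Chemoselective MnO2 oxidation of a benzylic alcohol, which stops cleanly at the aldehyde and does not touch the electron-rich rings.

**Step 7**
Reactants: 8 3,5-bis(benzyloxy)-4-[3,5-bis(benzyloxy)phenoxy]benzaldehyde
Product: 10 3,5-bis(benzyloxy)-4-[3,5-bis(benzyloxy)phenoxy]phenol, via aryl formate 9 (not isolated)
Conditions: mCPBA (1.4 equiv), CH2Cl2, 0 °C to rt; aq NaHCO3 wash, concentrate; then K2CO3 (0.2 equiv), MeOH–THF, rt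
Reagents that add atoms: mCPBA (3-chloroperoxybenzoic acid), OOC(=O)c1cccc(Cl)c1
Why: Baeyer–Villiger (Dakin-type) oxidation, in which the para-oxygenated 3,4,5-trioxygenated aryl group migrates in preference to hydrogen as in the trimethoxybenzaldehyde series, followed by mild methanolysis of the formate to free the unhindered phenol of ring B.

**Step 8**
Reactants: 11 dibenzyl malonate
Product: 12 dibenzyl 2-chloromalonate
Conditions: SO2Cl2 (1.05 equiv), CH2Cl2, 0 °C to 35 °C
Reagents that add atoms: sulfuryl chloride, ClS(Cl)(=O)=O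
Why: Electrophilic α-chlorination of the malonate enol, with one equivalent of reagent giving mainly the monochloride because the product enolises less readily.

**Step 9**
Reactants: 10 3,5-bis(benzyloxy)-4-[3,5-bis(benzyloxy)phenoxy]phenol; 12 dibenzyl 2-chloromalonate
Product: 13 dibenzyl 2-{3,5-bis(benzyloxy)-4-[3,5-bis(benzyloxy)phenoxy]phenoxy}malonate
Conditions: K2CO3 (2 equiv), DMF, 45 °C, Ar
Reagents that add atoms: none
Why: SN2 O-alkylation of the phenoxide by the doubly activated chloride (Williamson type, chloride chosen over bromide to avoid halogen transfer to the electron-rich rings), which forms the future hindered C–O bond of ring C without any metal.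

**Step 10**
Reactants: 13 dibenzyl 2-{3,5-bis(benzyloxy)-4-[3,5-bis(benzyloxy)phenoxy]phenoxy}malonate
Product: 14 3-(benzyloxy)-2-{3,5-bis(benzyloxy)-4-[3,5-bis(benzyloxy)phenoxy]phenoxy}-3-oxopropanoic acid (racemic half-ester)
Conditions: KOH (1.0 equiv), THF–H2O, 0 °C; then 1 M HCl to pH 2, 0 °C
Reagents that add atoms: potassium hydroxide, [K+].[OH-]
Why: Selective monosaponification of a symmetric malonate, where the first carboxylate formed shuts down attack on the second ester, and the stereocentre created is racemic, labile and of no consequence.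

**Step 11**
Reactants: 14 racemic half-ester
Product: 15 benzyl 2-{3,5-bis(benzyloxy)-4-[3,5-bis(benzyloxy)phenoxy]phenoxy}-3-chloro-3-oxopropanoate (racemic acid chloride, used crude)
Conditions: 1-chloro-N,N,2-trimethylprop-1-en-1-amine (1.1 equiv), CH2Cl2, 0 °C, 1 h; evaporate cold
Reagents that add atoms: 1-chloro-N,N,2-trimethylprop-1-en-1-amine (Ghosez reagent), CC(C)=C(Cl)N(C)C
Why: Neutral acid chloride formation with the Ghosez α-chloroenamine, which releases no HCl and avoids oxalyl chloride, a reagent that would acylate the phloroglucinol-type rings, while the stereocentre stays racemic.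

**Step 12**
Reactants: 16 dimethyl 3-oxopentanedioate (dimethyl acetonedicarboxylate)
Product: 17 dibenzyl 3-oxopentanedioate
Conditions: BnOH (2.5 equiv), toluene, reflux, MeOH distilled off
Reagents that add atoms: benzyl alcohol, OCc1ccccc1
Why: Uncatalysed thermal transesterification of a β-keto ester through its acylketene, driven by removal of methanol and run without base so that the diester does not self-condense.

**Step 13 (key step)**
Reactants: 15 racemic acid chloride; 17 dibenzyl 3-oxopentanedioate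
Product: 18 tribenzyl 1-{3,5-bis(benzyloxy)-4-[3,5-bis(benzyloxy)phenoxy]phenoxy}-2,4-dioxopentane-1,3,5-tricarboxylate (mixture of diastereomers and enol forms, used crude)
Conditions: 17 (1.3 equiv), MgCl2 (1.3 equiv), pyridine (3 equiv), CH2Cl2, 0 °C, 30 min; then 15, −10 °C to rt; cold 1 M HCl wash
Reagents that add atoms: none
Why: Intermolecular crossed Claisen-type C-acylation under soft enolisation, in which the chelated magnesium enolate of 17 is acylated on carbon by 15 (directly or through its ketene) and the very acidic tricarbonyl product is held as its magnesium chelate, so reversal and second acylation are blocked, and the two uncontrolled stereocentres are enolisable and vanish in the next step.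

**Step 14**
Reactants: 18 tribenzyl tricarbonyl triester
Product: 19 dibenzyl 5-{3,5-bis(benzyloxy)-4-[3,5-bis(benzyloxy)phenoxy]phenoxy}-2,4,6-trihydroxybenzene-1,3-dicarboxylate
Conditions: t-BuOK (3.3 equiv), THF, 0 °C to rt, Ar; then cold 1 M HCl
Reagents that add atoms: none
Why: Dieckmann (intramolecular Claisen) condensation in which the remaining activated CH2 attacks the benzyl ester next to the aryloxy carbon, and the six-membered triketone tautomerises at once to the phloroglucinol, an irreversible aromatic sink that also drains reversibly formed 2-pyranones through the released benzyloxide and erases all stereocentres.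

**Step 15**
Reactants: 19 dibenzyl 5-aryloxy-2,4,6-trihydroxyisophthalate
Product: 22 triphlorethol A, via isophthalic diacid 20 (not isolated), via benzoic monoacid 21 (not isolated)
Conditions: H2 (1 atm), 10% Pd/C, THF–MeOH, rt; filter under Ar, concentrate; then degassed H2O–1,4-dioxane, 90 °C, 2 h
Reagents that add atoms: none
Why: Global hydrogenolysis of four benzyl ethers and two benzyl esters leaves the diaryl ethers intact, and the 2,4,6-trihydroxy-substituted acids then lose CO2 on gentle heating by ipso-protonation of the very electron-rich ring (protodecarboxylation), so the air-sensitive heptaphenol never meets acid, base or a Lewis acid.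

**Compound list**
1 | 5-bromobenzene-1,3-diol | Oc1cc(O)cc(Br)c1 | starting material
2 | 1,3-bis(benzyloxy)-5-bromobenzene | Brc1cc(OCc2ccccc2)cc(OCc2ccccc2)c1 | intermediate
3 | 3,5-bis(benzyloxy)phenol | Oc1cc(OCc2ccccc2)cc(OCc2ccccc2)c1 | intermediate
4 | 4-bromo-3,5-dihydroxybenzoic acid | OC(=O)c1cc(O)c(Br)c(O)c1 | starting material
5 | benzyl 3,5-bis(benzyloxy)-4-bromobenzoate | O=C(OCc1ccccc1)c1cc(OCc2ccccc2)c(Br)c(OCc2ccccc2)c1 | intermediate
6 | benzyl 3,5-bis(benzyloxy)-4-[3,5-bis(benzyloxy)phenoxy]benzoate | O=C(OCc1ccccc1)c1cc(OCc2ccccc2)c(Oc2cc(OCc3ccccc3)cc(OCc3ccccc3)c2)c(OCc2ccccc2)c1 | intermediate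
7 | {3,5-bis(benzyloxy)-4-[3,5-bis(benzyloxy)phenoxy]phenyl}methanol | OCc1cc(OCc2ccccc2)c(Oc2cc(OCc3ccccc3)cc(OCc3ccccc3)c2)c(OCc2ccccc2)c1 | intermediate
8 | 3,5-bis(benzyloxy)-4-[3,5-bis(benzyloxy)phenoxy]benzaldehyde | O=Cc1cc(OCc2ccccc2)c(Oc2cc(OCc3ccccc3)cc(OCc3ccccc3)c2)c(OCc2ccccc2)c1 | intermediate
9 | 3,5-bis(benzyloxy)-4-[3,5-bis(benzyloxy)phenoxy]phenyl formate (aryl formate) | O=COc1cc(OCc2ccccc2)c(Oc2cc(OCc3ccccc3)cc(OCc3ccccc3)c2)c(OCc2ccccc2)c1 | intermediate
10 | 3,5-bis(benzyloxy)-4-[3,5-bis(benzyloxy)phenoxy]phenol | Oc1cc(OCc2ccccc2)c(Oc2cc(OCc3ccccc3)cc(OCc3ccccc3)c2)c(OCc2ccccc2)c1 | intermediate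
11 | dibenzyl malonate | O=C(OCc1ccccc1)CC(=O)OCc1ccccc1 | starting material
12 | dibenzyl 2-chloromalonate | O=C(OCc1ccccc1)C(Cl)C(=O)OCc1ccccc1 | intermediate
13 | dibenzyl 2-{3,5-bis(benzyloxy)-4-[3,5-bis(benzyloxy)phenoxy]phenoxy}malonate | O=C(OCc1ccccc1)C(Oc1cc(OCc2ccccc2)c(Oc2cc(OCc3ccccc3)cc(OCc3ccccc3)c2)c(OCc2ccccc2)c1)C(=O)OCc1ccccc1 | intermediate
14 | 3-(benzyloxy)-2-{3,5-bis(benzyloxy)-4-[3,5-bis(benzyloxy)phenoxy]phenoxy}-3-oxopropanoic acid (racemic) | OC(=O)C(Oc1cc(OCc2ccccc2)c(Oc2cc(OCc3ccccc3)cc(OCc3ccccc3)c2)c(OCc2ccccc2)c1)C(=O)OCc1ccccc1 | intermediate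
15 | benzyl 2-{3,5-bis(benzyloxy)-4-[3,5-bis(benzyloxy)phenoxy]phenoxy}-3-chloro-3-oxopropanoate (racemic) | ClC(=O)C(Oc1cc(OCc2ccccc2)c(Oc2cc(OCc3ccccc3)cc(OCc3ccccc3)c2)c(OCc2ccccc2)c1)C(=O)OCc1ccccc1 | intermediate
16 | dimethyl 3-oxopentanedioate | COC(=O)CC(=O)CC(=O)OC | starting material
17 | dibenzyl 3-oxopentanedioate | O=C(CC(=O)OCc1ccccc1)CC(=O)OCc1ccccc1 | intermediate
18 | tribenzyl 1-{3,5-bis(benzyloxy)-4-[3,5-bis(benzyloxy)phenoxy]phenoxy}-2,4-dioxopentane-1,3,5-tricarboxylate (stereocentres uncontrolled, enolisable) | O=C(OCc1ccccc1)C(Oc1cc(OCc2ccccc2)c(Oc2cc(OCc3ccccc3)cc(OCc3ccccc3)c2)c(OCc2ccccc2)c1)C(=O)C(C(=O)OCc1ccccc1)C(=O)CC(=O)OCc1ccccc1 | intermediate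
19 | dibenzyl 5-{3,5-bis(benzyloxy)-4-[3,5-bis(benzyloxy)phenoxy]phenoxy}-2,4,6-trihydroxybenzene-1,3-dicarboxylate | Oc1c(C(=O)OCc2ccccc2)c(O)c(C(=O)OCc2ccccc2)c(O)c1Oc1cc(OCc2ccccc2)c(Oc2cc(OCc3ccccc3)cc(OCc3ccccc3)c2)c(OCc2ccccc2)c1 | intermediate
20 | 5-[4-(3,5-dihydroxyphenoxy)-3,5-dihydroxyphenoxy]-2,4,6-trihydroxybenzene-1,3-dicarboxylic acid (isophthalic diacid) | Oc1c(C(=O)O)c(O)c(C(=O)O)c(O)c1Oc1cc(O)c(Oc2cc(O)cc(O)c2)c(O)c1 | intermediate
21 | 3-[4-(3,5-dihydroxyphenoxy)-3,5-dihydroxyphenoxy]-2,4,6-trihydroxybenzoic acid (benzoic monoacid) | Oc1cc(O)c(C(=O)O)c(O)c1Oc1cc(O)c(Oc2cc(O)cc(O)c2)c(O)c1 | intermediate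
22 | triphlorethol A (achiral) | Oc1cc(O)cc(Oc2c(O)cc(Oc3c(O)cc(O)cc3O)cc2O)c1 | target

**Total step count:** 15.
**Longest linear sequence:** 12 steps (1, 2, 4, 5, 6, 7, 9, 10, 11, 13, 14, 15).

**Three steps most likely to fail**

Step 4 (Ullmann coupling at a bromide flanked by two benzyloxy groups) may be slow, or may end in protodebromination.
- The fallback reverses the roles of the two rings. It sets out from 5 and 2 and comes back at 6, and step 2 is then not needed.
- Bromide 5 is borylated (B2pin2, PdCl2(dppf), KOAc, 1,4-dioxane, 90 °C) to benzyl 3,5-bis(benzyloxy)-4-(4,4,5,5-tetramethyl-1,3,2-dioxaborolan-2-yl)benzoate F1.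
- NaBO3·4H2O in THF–H2O at rt oxidises this to benzyl 3,5-bis(benzyloxy)-4-hydroxybenzoate F2.
- The crowded ring now serves as the phenol nucleophile and the unhindered bromide 2 as the electrophile (CuI, picolinic acid, K3PO4, DMSO, 90 °C), giving 6.

Step 13 (C-acylation) may suffer from ketene dimerisation, O-acylation, or cyclisation of 15 onto the activated ortho position of ring B.
- The fallback avoids every acyl halide. It sets out from diester 13 and from 17 and comes back at 19, by-passing 14 and 15.
- Compounds 13 and 17 (1.2 equiv) are heated with NaOCH2Ph (3 equiv) in toluene at 100 °C.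
- This is an ester-only [3+3] double Claisen cyclocondensation: an intermolecular Claisen followed by a Dieckmann closure in the same flask.
- It is driven by formation of the aromatic trisphenolate, and it is free of ester scrambling because every ester and alkoxide is benzylic.
- It makes no compound outside the list (entry F0).

Step 14 (Dieckmann aromatisation) may be overtaken by O-cyclisation to 2-pyranones.
- The fallback gives up the ring closure and brings in ring C as a finished arene. It sets out from 10 and 3 and comes back at 22.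
- Phenol 3 is benzylated (BnBr, K2CO3, DMF) to 1,3,5-tris(benzyloxy)benzene F3.
- Iodination with NIS in MeCN at 0 °C gives 1,3,5-tris(benzyloxy)-2-iodobenzene F4.
- F4 is coupled with phenol 10 (CuI, picolinic acid, K3PO4, DMSO, 90 °C) to triphlorethol A heptabenzyl ether F5.
- H2 over 10% Pd/C in THF–MeOH converts F5 into 22.

**Further compounds**
F1 | step 4 | benzyl 3,5-bis(benzyloxy)-4-(4,4,5,5-tetramethyl-1,3,2-dioxaborolan-2-yl)benzoate | O=C(OCc1ccccc1)c1cc(OCc2ccccc2)c(B2OC(C)(C)C(C)(C)O2)c(OCc2ccccc2)c1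
F2 | step 4 | benzyl 3,5-bis(benzyloxy)-4-hydroxybenzoate | O=C(OCc1ccccc1)c1cc(OCc2ccccc2)c(O)c(OCc2ccccc2)c1
F0 | step 13 | none | none
F3 | step 14 | 1,3,5-tris(benzyloxy)benzene | C(Oc1cc(OCc2ccccc2)cc(OCc2ccccc2)c1)c1ccccc1
F4 | step 14 | 1,3,5-tris(benzyloxy)-2-iodobenzene | Ic1c(OCc2ccccc2)cc(OCc2ccccc2)cc1OCc1ccccc1
F5 | step 14 | triphlorethol A heptabenzyl ether | c1ccccc1COc1cc(OCc2ccccc2)cc(Oc2c(OCc3ccccc3)cc(Oc3c(OCc4ccccc4)cc(OCc4ccccc4)cc3OCc3ccccc3)cc2OCc2ccccc2)c1
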